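**Assumption:** the given structure leaves the biaryl axis undefined, so it is not controlled; compounds 10, 12, 13 and 14 are carried as mixtures of the two atropisomers (from 13 on both have the (2S) centre).

## Retrosynthetic overview

1. 14 ⇐ 13: hydrogenolysis of six benzyl ethers, with no change at C-2.
2. 13 ⇐ 12: the O-1–C-2 bond of the flavanone is closed by an enantioselective 6-endo oxa-Michael reaction of the chalcone; this is the last ring formed and it sets the only stereocentre.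
3. 12 ⇐ 10 + 11: aldol condensation builds the enone.
4. 10 ⇐ 3 + 7: Suzuki–Miyaura union of flavone C-8 with a bromoacetophenone whose only free OH is para to the bromine, so the later ring closure can only give the 6-linked flavanone.
5. 3 ⇐ apigenin (flavone rings bought intact); 7 ⇐ 3,5-bis(benzyloxy)phenol by para-bromination, then ortho-acetylation.

Catalyst A (used in step 7) is 1-[3,5-bis(trifluoromethyl)phenyl]-3-(3,3-dimethyl-1-{[tris(4-methoxyphenyl)-λ5-phosphanylidene]amino}butan-2-yl)thiourea, SMILES `CC(C)(C)C(NC(=S)Nc1cc(cc(c1)C(F)(F)F)C(F)(F)F)CN=P(c1ccc(OC)cc1)(c1ccc(OC)cc1)c1ccc(OC)cc1`. It is derived from tert-leucine, and its hand is not drawn; which antipode gives the (2S) product must be fixed in a first screen of both.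

## Route

Step 1
Reactants: 1 apigenin
Product: 2 5,7-bis(benzyloxy)-2-[4-(benzyloxy)phenyl]-4H-chromen-4-one
Conditions: BnBr (4.5 equiv), K2CO3, Bu4NI (cat.), DMF, 80 °C
Reagents that add atoms: benzyl bromide, BrCc1ccccc1
Why: Williamson ether synthesis; the 7- and 4'-phenols alkylate fast, the hydrogen-bonded 5-OH follows at 80 °C with excess bromide, and the flavone ring is inert to carbonate.

Step 2
Reactants: 2 5,7-bis(benzyloxy)-2-[4-(benzyloxy)phenyl]-4H-chromen-4-one
Product: 3 5,7-bis(benzyloxy)-2-[4-(benzyloxy)phenyl]-8-iodo-4H-chromen-4-one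
Conditions: NIS (1.05 equiv), TFA (cat.), MeCN/CH2Cl2, 0 °C to rt, dark
Reagents that add atoms: N-iodosuccinimide, O=C1CCC(=O)N1I
Why: Electrophilic aromatic iodination; with O-5 alkylated, C-8 (para to O-5, ortho to O-7 and O-1, less crowded than C-6 between two benzyloxy groups) is the most nucleophilic carbon of ring A, the usual outcome for 5,7-dialkoxyflavones.

Step 3
Reactants: 4 3,5-bis(benzyloxy)phenol
Product: 5 3,5-bis(benzyloxy)-4-bromophenol
Conditions: NBS (1.0 equiv), CH2Cl2, −78 to −30 °C; chromatography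
Reagents that add atoms: N-bromosuccinimide, O=C1CCC(=O)N1Br
Why: Electrophilic aromatic bromination of an activated phenol at low temperature should go mainly para to the hydroxyl; the 2-bromo isomer is removed by chromatography and the wanted isomer is recognised by its symmetric NMR pattern (two equivalent ring protons).

Step 4
Reactants: 5 3,5-bis(benzyloxy)-4-bromophenol
Product: 7 1-[2,4-bis(benzyloxy)-3-bromo-6-hydroxyphenyl]ethan-1-one, via aryl acetate 6 (not isolated)
Conditions: AcOH, TFAA, 85% H3PO4 (cat.), CH2Cl2, 0 °C to rt; evaporate; K2CO3 (cat.), MeOH, 0 °C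
Reagents that add atoms: acetic acid, CC(=O)O
Why: Friedel–Crafts acylation with the mixed acetic–trifluoroacetic anhydride; the phenol is first O-acetylated, the only two ring C–H positions are equivalent and both ortho to that oxygen, so C-acetylation gives a single ketone, and methanolysis then frees the phenol para to the bromine (benzyl ethers should tolerate this acid strength for a short time at or below room temperature).

Step 5
Reactants: 3 5,7-bis(benzyloxy)-2-[4-(benzyloxy)phenyl]-8-iodo-4H-chromen-4-one, 8 pinacolborane, 7 1-[2,4-bis(benzyloxy)-3-bromo-6-hydroxyphenyl]ethan-1-one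
Product: 10 8-[3-acetyl-2,6-bis(benzyloxy)-4-hydroxyphenyl]-5,7-bis(benzyloxy)-2-[4-(benzyloxy)phenyl]-4H-chromen-4-one, via flavone-8-boronic acid pinacol ester 9 (not isolated)
Conditions: 3 (1.3 equiv), 8 (2 equiv), PdCl2(MeCN)2 (5 mol%), SPhos (10 mol%), Et3N, dioxane, 80 °C; then aq. K3PO4, 7 (1 equiv), 100 °C
Reagents that add atoms: none
Why: Pd-catalysed borylation of the aryl iodide with pinacolborane, then Suzuki–Miyaura coupling in the same flask; SPhos gives a monoligated zerovalent palladium species suited to joining two 2,6-dioxygenated partners, the free phenol and ketone of 7 tolerate aqueous K3PO4, and the biaryl axis forms without control.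

Step 6
Reactants: 10 8-[3-acetyl-2,6-bis(benzyloxy)-4-hydroxyphenyl]-5,7-bis(benzyloxy)-2-[4-(benzyloxy)phenyl]-4H-chromen-4-one, 11 4-(benzyloxy)benzaldehyde
Product: 12 8-{2,6-bis(benzyloxy)-3-[(2E)-3-(4-(benzyloxy)phenyl)prop-2-enoyl]-4-hydroxyphenyl}-5,7-bis(benzyloxy)-2-[4-(benzyloxy)phenyl]-4H-chromen-4-one
Conditions: 11 (1.5 equiv), KOH, EtOH/THF, rt; cold 1 M HCl to pH 5; chromatography
Reagents that add atoms: none
Why: Claisen–Schmidt aldol condensation; the methyl ketone enolate adds to the non-enolisable aldehyde and E1cB loss of water gives the (E)-enone, and because the product stays as its ring-open phenolate in strong base, cold acidification returns the chalcone and not the flavanone.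

Step 7
Reactants: 12 8-{2,6-bis(benzyloxy)-3-[(2E)-3-(4-(benzyloxy)phenyl)prop-2-enoyl]-4-hydroxyphenyl}-5,7-bis(benzyloxy)-2-[4-(benzyloxy)phenyl]-4H-chromen-4-one
Product: 13 (2S)-5,7-bis(benzyloxy)-2-[4-(benzyloxy)phenyl]-6-{5,7-bis(benzyloxy)-2-[4-(benzyloxy)phenyl]-4-oxo-4H-chromen-8-yl}-2,3-dihydro-4H-chromen-4-one
Conditions: catalyst A (10 mol%, the enantiomer that delivers (2S)-13), toluene, −20 °C; AcOH quench at −20 °C
Reagents that add atoms: none
Why: Proposed new method: an iminophosphorane base tethered to a thiourea has not been used to close an unactivated 2'-hydroxychalcone to a flavanone; the P=N base (much stronger than the phenol) turns the only free hydroxyl, which lies para to the biaryl carbon so that only the 6-linked ring can form, into a tight aminophosphonium phenoxide pair while the thiourea N–H bonds hold the enone carbonyl, so the oxygen adds 6-endo-trig to the Si face of C-β and the aminophosphonium N–H protonates the enolate, setting (2S) under catalyst control (checked by the positive Cotton effect near 330 nm); the ortho benzyloxy group twists the aroyl unit and makes ring closure strongly downhill, which keeps the retro-reaction and hence racemisation slow until the cold acid quench; the closest known reaction types are the cinchona-thiourea oxa-Michael cyclisation of activated alkylidene β-keto esters to flavanones and iminophosphorane-catalysed intramolecular oxa-Michael addition of alcohols to unsaturated esters.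

Step 8
Reactants: 13 (2S)-5,7-bis(benzyloxy)-2-[4-(benzyloxy)phenyl]-6-{5,7-bis(benzyloxy)-2-[4-(benzyloxy)phenyl]-4-oxo-4H-chromen-8-yl}-2,3-dihydro-4H-chromen-4-one
Product: 14 (2S)-6-[5,7-dihydroxy-2-(4-hydroxyphenyl)-4-oxo-4H-chromen-8-yl]-5,7-dihydroxy-2-(4-hydroxyphenyl)-2,3-dihydro-4H-chromen-4-one
Conditions: H2 (1 atm), 10% Pd/C, THF/MeOH, rt
Reagents that add atoms: none
Why: Catalytic hydrogenolysis of the six benzyl ethers under neutral conditions at 1 atm leaves the chromone double bond, both aryl ketones and the benzylic C-2–O bond untouched, and with no acid or base present the (2S) centre cannot open to the chalcone and racemise.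

## Compound list

1 | apigenin, 5,7-dihydroxy-2-(4-hydroxyphenyl)-4H-chromen-4-one | O=c1cc(-c2ccc(O)cc2)oc2cc(O)cc(O)c12 | starting material
2 | 5,7-bis(benzyloxy)-2-[4-(benzyloxy)phenyl]-4H-chromen-4-one | O=c1cc(-c2ccc(OCc3ccccc3)cc2)oc2cc(OCc3ccccc3)cc(OCc3ccccc3)c12 | intermediate
3 | 5,7-bis(benzyloxy)-2-[4-(benzyloxy)phenyl]-8-iodo-4H-chromen-4-one | O=c1cc(-c2ccc(OCc3ccccc3)cc2)oc2c(I)c(OCc3ccccc3)cc(OCc3ccccc3)c12 | intermediate
4 | 3,5-bis(benzyloxy)phenol | Oc1cc(OCc2ccccc2)cc(OCc2ccccc2)c1 | starting material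
5 | 3,5-bis(benzyloxy)-4-bromophenol | Oc1cc(OCc2ccccc2)c(Br)c(OCc2ccccc2)c1 | intermediate
6 | 2-acetyl-3,5-bis(benzyloxy)-4-bromophenyl acetate (not isolated) | CC(=O)Oc1cc(OCc2ccccc2)c(Br)c(OCc2ccccc2)c1C(C)=O | intermediate
7 | 1-[2,4-bis(benzyloxy)-3-bromo-6-hydroxyphenyl]ethan-1-one | CC(=O)c1c(O)cc(OCc2ccccc2)c(Br)c1OCc1ccccc1 | intermediate
8 | pinacolborane, 4,4,5,5-tetramethyl-1,3,2-dioxaborolane | CC1(C)OBOC1(C)C | starting material
9 | 5,7-bis(benzyloxy)-2-[4-(benzyloxy)phenyl]-8-(4,4,5,5-tetramethyl-1,3,2-dioxaborolan-2-yl)-4H-chromen-4-one (not isolated) | O=c1cc(-c2ccc(OCc3ccccc3)cc2)oc2c(B3OC(C)(C)C(C)(C)O3)c(OCc3ccccc3)cc(OCc3ccccc3)c12 | intermediate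
10 | 8-[3-acetyl-2,6-bis(benzyloxy)-4-hydroxyphenyl]-5,7-bis(benzyloxy)-2-[4-(benzyloxy)phenyl]-4H-chromen-4-one (axis not controlled) | CC(=O)c1c(O)cc(OCc2ccccc2)c(-c2c(OCc3ccccc3)cc(OCc3ccccc3)c3c(=O)cc(-c4ccc(OCc5ccccc5)cc4)oc23)c1OCc1ccccc1 | intermediate
11 | 4-(benzyloxy)benzaldehyde | O=Cc1ccc(OCc2ccccc2)cc1 | starting material
12 | 8-{2,6-bis(benzyloxy)-3-[(2E)-3-(4-(benzyloxy)phenyl)prop-2-enoyl]-4-hydroxyphenyl}-5,7-bis(benzyloxy)-2-[4-(benzyloxy)phenyl]-4H-chromen-4-one | O=C(/C=C/c1ccc(OCc2ccccc2)cc1)c1c(O)cc(OCc2ccccc2)c(-c2c(OCc3ccccc3)cc(OCc3ccccc3)c3c(=O)cc(-c4ccc(OCc5ccccc5)cc4)oc23)c1OCc1ccccc1 | intermediate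
13 | (2S)-5,7-bis(benzyloxy)-2-[4-(benzyloxy)phenyl]-6-{5,7-bis(benzyloxy)-2-[4-(benzyloxy)phenyl]-4-oxo-4H-chromen-8-yl}-2,3-dihydro-4H-chromen-4-one | O=C1C[C@@H](c2ccc(OCc3ccccc3)cc2)Oc2cc(OCc3ccccc3)c(-c3c(OCc4ccccc4)cc(OCc4ccccc4)c4c(=O)cc(-c5ccc(OCc6ccccc6)cc5)oc34)c(OCc3ccccc3)c21 | intermediate
14 | (2S)-6-[5,7-dihydroxy-2-(4-hydroxyphenyl)-4-oxo-4H-chromen-8-yl]-5,7-dihydroxy-2-(4-hydroxyphenyl)-2,3-dihydro-4H-chromen-4-one | O=C1C[C@@H](c2ccc(O)cc2)Oc2cc(O)c(-c3c(O)cc(O)c4c(=O)cc(-c5ccc(O)cc5)oc34)c(O)c21 | target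

## Step count and risks

Total step count: 8. Longest linear sequence: 6 steps (1, 2, 5, 6, 7, 8 from apigenin; equally 3, 4, 5, 6, 7, 8 from 3,5-bis(benzyloxy)phenol).

The three steps most likely to fail:

**Step 7 (the proposed ring closure).** The risks are low turnover with the electron-rich enone, low enantioselectivity, or erosion of ee by the retro-reaction. The fallback uses known chemistry, sets out from 12 and comes back at 13. Chalcone 12 is cyclised without stereocontrol (NaOAc, EtOH/THF, reflux) to racemic (2RS)-5,7-bis(benzyloxy)-2-[4-(benzyloxy)phenyl]-6-{5,7-bis(benzyloxy)-2-[4-(benzyloxy)phenyl]-4-oxo-4H-chromen-8-yl}-2,3-dihydro-4H-chromen-4-one F8. Preparative supercritical-fluid chromatography on an amylose-based chiral phase then gives 13 and the (2R)-enantiomer F9. F9 is reopened to 12 with KOH in EtOH and recycled.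

**Step 5 (tetra-ortho-substituted biaryl).** The risks are protodeboronation of 9 and slow oxidative addition into the phenoxide form of 7. The fallback reverses the roles of the partners and installs the acetyl group after the biaryl bond; it sets out from 5 and 3 and comes back at 10. Bromophenol 5 is silylated (iPr3SiCl, imidazole, DMF) to [3,5-bis(benzyloxy)-4-bromophenoxy]tri(propan-2-yl)silane F3. Bromine–lithium exchange (n-BuLi, THF, −78 °C) with B(OiPr)3 present, then aqueous NH4Cl, gives [2,6-bis(benzyloxy)-4-{[tri(propan-2-yl)silyl]oxy}phenyl]boronic acid F4. F4 is coupled with iodide 3 (Pd(OAc)2, SPhos, K3PO4, toluene/H2O, 100 °C) to 5,7-bis(benzyloxy)-2-[4-(benzyloxy)phenyl]-8-[2,6-bis(benzyloxy)-4-{[tri(propan-2-yl)silyl]oxy}phenyl]-4H-chromen-4-one F5. Bu4NF/AcOH in THF frees 5,7-bis(benzyloxy)-2-[4-(benzyloxy)phenyl]-8-[2,6-bis(benzyloxy)-4-hydroxyphenyl]-4H-chromen-4-one F6, whose two free ring positions are equivalent. Acetylation under the conditions of step 4 passes through 2-acetyl-3,5-bis(benzyloxy)-4-{5,7-bis(benzyloxy)-2-[4-(benzyloxy)phenyl]-4-oxo-4H-chromen-8-yl}phenyl acetate F7, and methanolysis gives 10.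

**Step 4 (C-acetylation beside benzyl ethers).** The risks are acid-induced debenzylation and a sluggish reaction of the O-acetylated ring. The fallback avoids acid altogether; it sets out from 5 and comes back at 7. Magnesium-mediated ortho-formylation (MgCl2, Et3N, paraformaldehyde, MeCN, reflux) gives 2,4-bis(benzyloxy)-3-bromo-6-hydroxybenzaldehyde F1. MeMgBr (3 equiv, THF, −78 to 0 °C) gives racemic 1-[2,4-bis(benzyloxy)-3-bromo-6-hydroxyphenyl]ethan-1-ol F2. MnO2 in CH2Cl2 oxidises F2 to ketone 7.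

## Further compounds

F1 | step 4 | 2,4-bis(benzyloxy)-3-bromo-6-hydroxybenzaldehyde | O=Cc1c(O)cc(OCc2ccccc2)c(Br)c1OCc1ccccc1
F2 | step 4 | 1-[2,4-bis(benzyloxy)-3-bromo-6-hydroxyphenyl]ethan-1-ol (racemic) | CC(O)c1c(O)cc(OCc2ccccc2)c(Br)c1OCc1ccccc1
F3 | step 5 | [3,5-bis(benzyloxy)-4-bromophenoxy]tri(propan-2-yl)silane | CC(C)[Si](Oc1cc(OCc2ccccc2)c(Br)c(OCc2ccccc2)c1)(C(C)C)C(C)C
F4 | step 5 | [2,6-bis(benzyloxy)-4-{[tri(propan-2-yl)silyl]oxy}phenyl]boronic acid | OB(O)c1c(OCc2ccccc2)cc(O[Si](C(C)C)(C(C)C)C(C)C)cc1OCc1ccccc1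
F5 | step 5 | 5,7-bis(benzyloxy)-2-[4-(benzyloxy)phenyl]-8-[2,6-bis(benzyloxy)-4-{[tri(propan-2-yl)silyl]oxy}phenyl]-4H-chromen-4-one | CC(C)[Si](Oc1cc(OCc2ccccc2)c(-c2c(OCc3ccccc3)cc(OCc3ccccc3)c3c(=O)cc(-c4ccc(OCc5ccccc5)cc4)oc23)c(OCc2ccccc2)c1)(C(C)C)C(C)C
F6 | step 5 | 5,7-bis(benzyloxy)-2-[4-(benzyloxy)phenyl]-8-[2,6-bis(benzyloxy)-4-hydroxyphenyl]-4H-chromen-4-one | Oc1cc(OCc2ccccc2)c(-c2c(OCc3ccccc3)cc(OCc3ccccc3)c3c(=O)cc(-c4ccc(OCc5ccccc5)cc4)oc23)c(OCc2ccccc2)c1
F7 | step 5 | 2-acetyl-3,5-bis(benzyloxy)-4-{5,7-bis(benzyloxy)-2-[4-(benzyloxy)phenyl]-4-oxo-4H-chromen-8-yl}phenyl acetate | CC(=O)Oc1cc(OCc2ccccc2)c(-c2c(OCc3ccccc3)cc(OCc3ccccc3)c3c(=O)cc(-c4ccc(OCc5ccccc5)cc4)oc23)c(OCc2ccccc2)c1C(C)=O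
F8 | step 7 | (2RS)-5,7-bis(benzyloxy)-2-[4-(benzyloxy)phenyl]-6-{5,7-bis(benzyloxy)-2-[4-(benzyloxy)phenyl]-4-oxo-4H-chromen-8-yl}-2,3-dihydro-4H-chromen-4-one (racemate) | O=C1CC(c2ccc(OCc3ccccc3)cc2)Oc2cc(OCc3ccccc3)c(-c3c(OCc4ccccc4)cc(OCc4ccccc4)c4c(=O)cc(-c5ccc(OCc6ccccc6)cc5)oc34)c(OCc3ccccc3)c21
F9 | step 7 | (2R)-5,7-bis(benzyloxy)-2-[4-(benzyloxy)phenyl]-6-{5,7-bis(benzyloxy)-2-[4-(benzyloxy)phenyl]-4-oxo-4H-chromen-8-yl}-2,3-dihydro-4H-chromen-4-one | O=C1C[C@H](c2ccc(OCc3ccccc3)cc2)Oc2cc(OCc3ccccc3)c(-c3c(OCc4ccccc4)cc(OCc4ccccc4)c4c(=O)cc(-c5ccc(OCc6ccccc6)cc5)oc34)c(OCc3ccccc3)c21
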